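**Strategy.** The 1,2-dioxane is cut at C6–O1 and O2–C3. Ring carbons C3 and C6 each carry one peroxide oxygen and are linked through C4–C5, so both can start as carbonyl-level carbons of an open chain: C3 as the ketone of a β-keto ester and C6 as the inner carbon of a methylidene group. Ozonolysis in methanol turns C6 into a methoxy hydroperoxide that closes onto the C3 ketone, giving the ring and the O–O bond in one flask. The precursor is methyl (4R)-4-ethyl-6-methylidene-3-oxooctanoate; its C4 ethyl group later steers axial allylation at C6 and axial hydride delivery at C3, and the dienyl chain is finished by two Negishi couplings.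

Key step: step 6

Assumption: ring atoms are numbered O1, O2, C3 (acetate arm), C4, C5, C6 and the side chain C7 to C14 outward from C6; the C3/C6 ketal-epimer mixtures of 17 and 21 are carried on unseparated because both centres later pass through planar cations.

**Step 1**
Reactants: 1 (4S)-4-benzyl-1,3-oxazolidin-2-one; 2 butanoyl chloride
Product: 3 (4S)-4-benzyl-3-butanoyl-1,3-oxazolidin-2-one
Conditions: Et3N, DMAP (cat.), CH2Cl2, 0 → 23 °C
Reagents that add atoms: none
Why: N-acylation of the oxazolidinone by the acid chloride (nucleophilic acyl substitution under DMAP catalysis) is routine and creates no stereocentre.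

**Step 2**
Reactants: 3 (4S)-4-benzyl-3-butanoyl-1,3-oxazolidin-2-one; 4 2,3-dibromoprop-1-ene
Product: 6 (4S)-4-benzyl-3-[(2R)-4-bromo-2-ethylpent-4-enoyl]-1,3-oxazolidin-2-one, via sodium enolate 5 (not isolated)
Conditions: NaN(SiMe3)2, THF, −78 °C; then 4 (3 equiv), −78 → −40 °C
Reagents that add atoms: none
Why: Evans asymmetric alkylation: the chelated sodium Z-enolate 5 should be attacked by the allylic bromide on the face opposite the benzyl group, which sets the future C4 as R, while the vinylic bromide stays inert.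

**Step 3**
Reactants: 6 (4S)-4-benzyl-3-[(2R)-4-bromo-2-ethylpent-4-enoyl]-1,3-oxazolidin-2-one
Product: 7 (4S)-4-benzyl-3-[(2R)-2-ethyl-4-methylidenehexanoyl]-1,3-oxazolidin-2-one
Conditions: Et2Zn (1.5 equiv), Pd(dppf)Cl2 (5 mol %), THF, 50 °C
Reagents that add atoms: diethylzinc CC[Zn]CC
Why: Negishi coupling of the 2-bromoalkene with Et2Zn replaces bromine by ethyl under neutral conditions that touch neither the imide nor the α-stereocentre.

**Step 4**
Reactants: 7 (4S)-4-benzyl-3-[(2R)-2-ethyl-4-methylidenehexanoyl]-1,3-oxazolidin-2-one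
Product: 9 (2R)-2-ethyl-4-methylidenehexanoic acid, via peroxy acid 8 (not isolated)
Conditions: LiOH, H2O2, THF/H2O (3:1), 0 °C; then Na2SO3; then 1 M HCl
Reagents that add atoms: hydrogen peroxide OO
Why: Hydroperoxide cleavage of the Evans imide (LiOOH attacks the exocyclic carbonyl) followed by sulfite reduction of peracid 8 should give the acid without epimerisation, and the isolated alkene is inert to alkaline H2O2.

**Step 5**
Reactants: 9 (2R)-2-ethyl-4-methylidenehexanoic acid; 10 potassium monomethyl malonate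
Product: 13 methyl (4R)-4-ethyl-6-methylidene-3-oxooctanoate, via acyl imidazolide 11 (not isolated), via acylmalonate half ester 12 (not isolated)
Conditions: CDI, THF, 23 °C; then 10, MgCl2, THF, 23 → 40 °C; 1 M HCl work-up
Reagents that add atoms: none
Why: Masamune magnesium malonate homologation: the acyl imidazolide C-acylates the magnesium malonate and decarboxylation gives the β-keto ester under near-neutral conditions that should preserve the adjacent stereocentre.

**Step 6**
Reactants: 13 methyl (4R)-4-ethyl-6-methylidene-3-oxooctanoate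
Product: 17 methyl 2-[(4R)-4,6-diethyl-3-hydroxy-6-methoxy-1,2-dioxan-3-yl]acetate (C3/C6 ketal epimer mixture), via primary ozonide 14 (not isolated), via carbonyl oxide 15 (not isolated), via methoxy hydroperoxide 16 (not isolated)
Conditions: O3, MeOH/CH2Cl2 (5:1), Sudan Red 7B, −78 °C; N2 purge; then 23 °C, 12 h
Reagents that add atoms: ozone [O-][O+]=O; methanol CO
Why: Ozone adds to the electron-rich 1,1-disubstituted alkene to give primary ozonide 14, whose cycloreversion expels formaldehyde and leaves carbonyl oxide 15 on the more substituted carbon C6, and methanol captures 15 as the α-methoxy hydroperoxide 16. On warming, the OOH oxygen adds to the electrophilic C3 ketone in a 6-exo-trig hemiketalisation, so the C6–O1 and O2–C3 bonds and the 1,2-dioxane ring arise in one flask. The closest known chemistry is Criegee ozonolysis of 2,2-disubstituted terminal alkenes in methanol and the cyclisation of γ-hydroperoxy ketones to 1,2-dioxan-3-ols. No new stereocentre needs control: C3 and C6 form as ketal epimers that are both ionised later, and C4 should survive because the medium is neutral and cold. The step needs ozone to take the alkene and not the small enol fraction of the keto ester, which the far higher alkene reactivity at −78 °C and the dye end point should secure, and it needs methanol capture to beat intramolecular ozonide formation with the ketone, which methanol as bulk solvent should secure.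

**Step 7**
Reactants: 17 methyl 2-[(4R)-4,6-diethyl-3-hydroxy-6-methoxy-1,2-dioxan-3-yl]acetate; 18 allyltrimethylsilane
Product: 21 methyl 2-[(4R,6R)-4,6-diethyl-6-(prop-2-en-1-yl)-3-(trimethylsilyloxy)-1,2-dioxan-3-yl]acetate (C3 epimer mixture), via C3 silyl ether 19 (not isolated), via C6 peroxycarbenium triflate 20 (not isolated)
Conditions: 2,6-lutidine (1.1 equiv), Me3SiOTf (1.1 equiv), CH2Cl2, −78 °C; then 18 (4 equiv), Me3SiOTf (1.2 equiv), −78 °C
Reagents that add atoms: trimethylsilyl trifluoromethanesulfonate C[Si](C)(C)OS(=O)(=O)C(F)(F)F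
Why: Sakurai-type allylation of a cyclic peroxyketal: once the C3 hydroxyl is capped as its silyl ether, Me3SiOTf should ionise only the C6 methoxy group (C3 is deactivated by the ester arm and carries the poorer leaving group), and allyltrimethylsilane attacks half-chair cation 20 axially, trans to the pseudo-equatorial C4 ethyl group, which sets C6.

**Step 8**
Reactants: 21 methyl 2-[(4R,6R)-4,6-diethyl-6-(prop-2-en-1-yl)-3-(trimethylsilyloxy)-1,2-dioxan-3-yl]acetate
Product: 23 methyl 2-[(3S,4R,6R)-4,6-diethyl-6-(prop-2-en-1-yl)-1,2-dioxan-3-yl]acetate, via C3 peroxycarbenium triflate 22 (not isolated)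
Conditions: Et3SiH (5 equiv), Me3SiOTf (1.2 equiv), CH2Cl2, −78 → −30 °C
Reagents that add atoms: none
Why: Ionic hydrogenation of the silylated peroxy hemiketal: loss of the silyloxy group gives cation 22, conformationally locked by the two equatorial ethyl groups, and Et3SiH should deliver hydride axially so that the acetate arm ends equatorial and trans to the C4 ethyl group (3S).

**Step 9**
Reactants: 23 methyl 2-[(3S,4R,6R)-4,6-diethyl-6-(prop-2-en-1-yl)-1,2-dioxan-3-yl]acetate
Product: 24 methyl 2-[(3S,4R,6S)-4,6-diethyl-6-[(1E)-prop-1-en-1-yl]-1,2-dioxan-3-yl]acetate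
Conditions: Pd(dba)2 (3 mol %), P(t-Bu)3 (3 mol %), i-PrCOCl (3 mol %), toluene, 50 °C
Reagents that add atoms: none
Why: Palladium hydride-catalysed alkene isomerisation (hydropalladation then β-hydride elimination) should move the terminal double bond one position to the more stable internal alkene, which cannot migrate past the quaternary C6, and any Z isomer converges in step 10.

**Step 10**
Reactants: 24 methyl 2-[(3S,4R,6S)-4,6-diethyl-6-[(1E)-prop-1-en-1-yl]-1,2-dioxan-3-yl]acetate
Product: 26 methyl 2-[(3S,4R,6S)-4,6-diethyl-6-formyl-1,2-dioxan-3-yl]acetate, via ozonide 25 (not isolated)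
Conditions: O3, CH2Cl2, −78 °C; then PPh3, −78 → 23 °C
Reagents that add atoms: ozone [O-][O+]=O
Why: Ozonolysis with reductive work-up cleaves the only alkene to the C7 aldehyde; PPh3 reduces the ozonide far faster than the hindered dialkyl peroxide, and the quaternary C6 cannot epimerise.

**Step 11**
Reactants: 26 methyl 2-[(3S,4R,6S)-4,6-diethyl-6-formyl-1,2-dioxan-3-yl]acetate
Product: 27 methyl 2-[(3S,4R,6S)-6-(2,2-dibromoethenyl)-4,6-diethyl-1,2-dioxan-3-yl]acetate
Conditions: CBr4 (2 equiv), PPh3 (4 equiv), CH2Cl2, 0 °C; then 26, 0 °C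
Reagents that add atoms: carbon tetrabromide BrC(Br)(Br)Br
Why: Ramirez (Corey–Fuchs) dibromo-olefination with the preformed ylide Ph3P=CBr2 converts the aldehyde into the 1,1-dibromoalkene under neutral conditions that should leave ester and peroxide intact.

**Step 12**
Reactants: 28 (3E)-hex-3-enoic acid; 1 (4S)-4-benzyl-1,3-oxazolidin-2-one
Product: 30 (4S)-4-benzyl-3-[(3E)-hex-3-enoyl]-1,3-oxazolidin-2-one, via mixed pivalic anhydride 29 (not isolated)
Conditions: t-BuCOCl, Et3N, THF, −20 °C; then 1, LiCl, −20 → 23 °C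
Reagents that add atoms: none
Why: Mixed-anhydride N-acylation of the oxazolidinone is standard and mild enough to keep the β,γ-double bond unconjugated and E.

**Step 13**
Reactants: 30 (4S)-4-benzyl-3-[(3E)-hex-3-enoyl]-1,3-oxazolidin-2-one
Product: 32 (4S)-4-benzyl-3-[(2S,3E)-2-ethylhex-3-enoyl]-1,3-oxazolidin-2-one, via sodium dienolate 31 (not isolated)
Conditions: NaN(SiMe3)2, THF, −78 °C; then EtI (5 equiv), −78 → −40 °C
Reagents that add atoms: iodoethane CCI
Why: Evans asymmetric alkylation: the chelated sodium dienolate 31 should be ethylated at its α-carbon from the face opposite the benzyl group, which sets the stereocentre as S while the 3E geometry is retained.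

**Step 14**
Reactants: 32 (4S)-4-benzyl-3-[(2S,3E)-2-ethylhex-3-enoyl]-1,3-oxazolidin-2-one
Product: 33 (2S,3E)-2-ethylhex-3-en-1-ol
Conditions: LiBH4, H2O (1 equiv), Et2O, 0 °C
Reagents that add atoms: none
Why: Reductive removal of the auxiliary with LiBH4 (hydride attack at the exocyclic imide carbonyl) should give the primary alcohol without touching the stereocentre or the alkene.

**Step 15**
Reactants: 33 (2S,3E)-2-ethylhex-3-en-1-ol
Product: 34 (3E,5S)-5-(iodomethyl)hept-3-ene
Conditions: PPh3, I2, imidazole, CH2Cl2, 0 → 23 °C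
Reagents that add atoms: iodine II
Why: Appel-type iodination converts the primary alcohol into the iodide by SN2 displacement at the CH2 group, one carbon away from the stereocentre.

**Step 16**
Reactants: 27 methyl 2-[(3S,4R,6S)-6-(2,2-dibromoethenyl)-4,6-diethyl-1,2-dioxan-3-yl]acetate; 34 (3E,5S)-5-(iodomethyl)hept-3-ene
Product: 36 methyl 2-[(3S,4R,6S)-6-[(1Z,4R,5E)-2-bromo-4-ethylocta-1,5-dien-1-yl]-4,6-diethyl-1,2-dioxan-3-yl]acetate, via alkylzinc iodide 35 (not isolated)
Conditions: 34, Zn dust, LiCl, THF, 35 °C; then 27, Pd(DPEphos)Cl2 (5 mol %), THF, 0 → 23 °C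
Reagents that add atoms: none
Why: Zinc insertion into the primary iodide followed by trans-selective Negishi monoalkylation of the 1,1-dibromoalkene: zerovalent palladium should insert into the less hindered C–Br bond trans to the quaternary C6, so the chain enters trans to C6, and the β-stereocentre of zinc reagent 35 is configurationally stable.

**Step 17**
Reactants: 36 methyl 2-[(3S,4R,6S)-6-[(1Z,4R,5E)-2-bromo-4-ethylocta-1,5-dien-1-yl]-4,6-diethyl-1,2-dioxan-3-yl]acetate
Product: 37 methyl 2-[(3S,4R,6S)-6-[(1E,4R,5E)-2,4-diethylocta-1,5-dien-1-yl]-4,6-diethyl-1,2-dioxan-3-yl]acetate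
Conditions: Et2Zn (2 equiv), Pd[P(t-Bu)3]2 (5 mol %), THF, 23 °C
Reagents that add atoms: diethylzinc CC[Zn]CC
Why: A second Negishi coupling with the bulky trialkylphosphine catalyst, which couples alkenyl bromides with alkylzincs with retention of geometry, should place ethyl cis to C6 and complete the E-trisubstituted alkene.

**Step 18**
Reactants: 37 methyl 2-[(3S,4R,6S)-6-[(1E,4R,5E)-2,4-diethylocta-1,5-dien-1-yl]-4,6-diethyl-1,2-dioxan-3-yl]acetate
Product: 38 2-[(3S,4R,6S)-6-[(1E,4R,5E)-2,4-diethylocta-1,5-dien-1-yl]-4,6-diethyl-1,2-dioxan-3-yl]acetic acid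
Conditions: LiOH, THF/MeOH/H2O, 0 °C; then 1 M HCl to pH 3
Reagents that add atoms: lithium hydroxide [Li+].[OH-]
Why: Saponification of the methyl ester at 0 °C is tolerated by dialkyl peroxides of this type, and any reversible retro-oxa-Michael opening would re-close to the same, thermodynamically preferred 3,4-trans isomer.

**Compound list**

1 | (4S)-4-benzyl-1,3-oxazolidin-2-one | O=C1N[C@@H](Cc2ccccc2)CO1 | starting material
2 | butanoyl chloride | CCCC(Cl)=O | starting material
3 | (4S)-4-benzyl-3-butanoyl-1,3-oxazolidin-2-one | CCCC(=O)N1[C@@H](Cc2ccccc2)COC1=O | intermediate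
4 | 2,3-dibromoprop-1-ene | C=C(Br)CBr | starting material
5 | sodium (1Z)-1-[(4S)-4-benzyl-2-oxo-1,3-oxazolidin-3-yl]but-1-en-1-olate | CC/C=C(\[O-])N1[C@@H](Cc2ccccc2)COC1=O.[Na+] | intermediate
6 | (4S)-4-benzyl-3-[(2R)-4-bromo-2-ethylpent-4-enoyl]-1,3-oxazolidin-2-one | C=C(Br)C[C@@H](CC)C(=O)N1[C@@H](Cc2ccccc2)COC1=O | intermediate
7 | (4S)-4-benzyl-3-[(2R)-2-ethyl-4-methylidenehexanoyl]-1,3-oxazolidin-2-one | C=C(CC)C[C@@H](CC)C(=O)N1[C@@H](Cc2ccccc2)COC1=O | intermediate
8 | (2R)-2-ethyl-4-methylidenehexaneperoxoic acid | C=C(CC)C[C@@H](CC)C(=O)OO | intermediate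
9 | (2R)-2-ethyl-4-methylidenehexanoic acid | C=C(CC)C[C@@H](CC)C(=O)O | intermediate
10 | potassium monomethyl malonate | COC(=O)CC(=O)[O-].[K+] | starting material
11 | (2R)-2-ethyl-1-(1H-imidazol-1-yl)-4-methylidenehexan-1-one | C=C(CC)C[C@@H](CC)C(=O)n1ccnc1 | intermediate
12 | (4R)-4-ethyl-2-(methoxycarbonyl)-6-methylidene-3-oxooctanoic acid (C2 epimers) | C=C(CC)C[C@@H](CC)C(=O)C(C(=O)O)C(=O)OC | intermediate
13 | methyl (4R)-4-ethyl-6-methylidene-3-oxooctanoate | C=C(CC)C[C@@H](CC)C(=O)CC(=O)OC | intermediate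
14 | methyl (4R)-4-ethyl-5-(4-ethyl-1,2,3-trioxolan-4-yl)-3-oxopentanoate (primary ozonide) | CCC1(C[C@@H](CC)C(=O)CC(=O)OC)COOO1 | intermediate
15 | C6 carbonyl oxide of methyl (4R)-4-ethyl-3,6-dioxooctanoate | CCC(=[O+][O-])C[C@@H](CC)C(=O)CC(=O)OC | intermediate
16 | methyl (4R)-4-ethyl-6-hydroperoxy-6-methoxy-3-oxooctanoate (C6 epimers) | CCC(OC)(OO)C[C@@H](CC)C(=O)CC(=O)OC | intermediate
17 | methyl 2-[(4R)-4,6-diethyl-3-hydroxy-6-methoxy-1,2-dioxan-3-yl]acetate (C3/C6 epimers) | CCC1(OC)C[C@@H](CC)C(O)(CC(=O)OC)OO1 | intermediate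
18 | allyltrimethylsilane | C=CC[Si](C)(C)C | starting material
19 | methyl 2-[(4R)-4,6-diethyl-6-methoxy-3-(trimethylsilyloxy)-1,2-dioxan-3-yl]acetate (C3/C6 epimers) | CCC1(OC)C[C@@H](CC)C(O[Si](C)(C)C)(CC(=O)OC)OO1 | intermediate
20 | peroxycarbenium triflate formed from 19 by loss of the C6 methoxy group (C6=O1 cation) | CCC1=[O+]OC(O[Si](C)(C)C)(CC(=O)OC)[C@H](CC)C1.[O-]S(=O)(=O)C(F)(F)F | intermediate
21 | methyl 2-[(4R,6R)-4,6-diethyl-6-(prop-2-en-1-yl)-3-(trimethylsilyloxy)-1,2-dioxan-3-yl]acetate (C3 epimers) | C=CC[C@]1(CC)C[C@@H](CC)C(O[Si](C)(C)C)(CC(=O)OC)OO1 | intermediate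
22 | peroxycarbenium triflate formed from 21 by loss of the C3 silyloxy group (C3=O2 cation) | C=CC[C@]1(CC)C[C@@H](CC)C(CC(=O)OC)=[O+]O1.[O-]S(=O)(=O)C(F)(F)F | intermediate
23 | methyl 2-[(3S,4R,6R)-4,6-diethyl-6-(prop-2-en-1-yl)-1,2-dioxan-3-yl]acetate | C=CC[C@]1(CC)C[C@@H](CC)[C@H](CC(=O)OC)OO1 | intermediate
24 | methyl 2-[(3S,4R,6S)-4,6-diethyl-6-[(1E)-prop-1-en-1-yl]-1,2-dioxan-3-yl]acetate | C/C=C/[C@]1(CC)C[C@@H](CC)[C@H](CC(=O)OC)OO1 | intermediate
25 | methyl 2-[(3S,4R,6S)-4,6-diethyl-6-(5-methyl-1,2,4-trioxolan-3-yl)-1,2-dioxan-3-yl]acetate (ozonide, epimers in the trioxolane) | CC1OC(OO1)[C@]2(CC)C[C@@H](CC)[C@H](CC(=O)OC)OO2 | intermediate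
26 | methyl 2-[(3S,4R,6S)-4,6-diethyl-6-formyl-1,2-dioxan-3-yl]acetate | O=C[C@]1(CC)C[C@@H](CC)[C@H](CC(=O)OC)OO1 | intermediate
27 | methyl 2-[(3S,4R,6S)-6-(2,2-dibromoethenyl)-4,6-diethyl-1,2-dioxan-3-yl]acetate | BrC(Br)=C[C@]1(CC)C[C@@H](CC)[C@H](CC(=O)OC)OO1 | intermediate
28 | (3E)-hex-3-enoic acid | CC/C=C/CC(=O)O | starting material
29 | (3E)-hex-3-enoic 2,2-dimethylpropanoic anhydride | CC/C=C/CC(=O)OC(=O)C(C)(C)C | intermediate
30 | (4S)-4-benzyl-3-[(3E)-hex-3-enoyl]-1,3-oxazolidin-2-one | CC/C=C/CC(=O)N1[C@@H](Cc2ccccc2)COC1=O | intermediate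
31 | sodium (1Z,3E)-1-[(4S)-4-benzyl-2-oxo-1,3-oxazolidin-3-yl]hexa-1,3-dien-1-olate | CC/C=C/C=C(\[O-])N1[C@@H](Cc2ccccc2)COC1=O.[Na+] | intermediate
32 | (4S)-4-benzyl-3-[(2S,3E)-2-ethylhex-3-enoyl]-1,3-oxazolidin-2-one | CC/C=C/[C@H](CC)C(=O)N1[C@@H](Cc2ccccc2)COC1=O | intermediate
33 | (2S,3E)-2-ethylhex-3-en-1-ol | CC/C=C/[C@H](CC)CO | intermediate
34 | (3E,5S)-5-(iodomethyl)hept-3-ene | CC/C=C/[C@H](CC)CI | intermediate
35 | [(2S,3E)-2-ethylhex-3-en-1-yl]zinc iodide | CC/C=C/[C@H](CC)C[Zn]I | intermediate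
36 | methyl 2-[(3S,4R,6S)-6-[(1Z,4R,5E)-2-bromo-4-ethylocta-1,5-dien-1-yl]-4,6-diethyl-1,2-dioxan-3-yl]acetate | CC/C=C/[C@H](CC)C/C(Br)=C/[C@]1(CC)C[C@@H](CC)[C@H](CC(=O)OC)OO1 | intermediate
37 | methyl 2-[(3S,4R,6S)-6-[(1E,4R,5E)-2,4-diethylocta-1,5-dien-1-yl]-4,6-diethyl-1,2-dioxan-3-yl]acetate | CC/C=C/[C@H](CC)C/C(=C/[C@]1(CC)C[C@@H](CC)[C@H](CC(=O)OC)OO1)CC | intermediate
38 | 2-[(3S,4R,6S)-6-[(1E,4R,5E)-2,4-diethylocta-1,5-dien-1-yl]-4,6-diethyl-1,2-dioxan-3-yl]acetic acid | CC/C=C/[C@H](CC)C/C(=C/[C@]1(CC)C[C@@H](CC)[C@H](CC(=O)O)OO1)CC | target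

**Step count.** Total: 18 steps. Longest linear sequence: 14 steps (steps 1–11, then 16–18); steps 12–15 form the side-chain branch.

**Steps most likely to fail**

Step 6. Ozone may be consumed by the enol tautomer of the keto ester, the carbonyl oxide may be captured by the C3 ketone as a bicyclic ozonide before methanol adds, or ring closure of the hydroperoxide may stay incomplete. The fallback takes the O–O unit from hydrogen peroxide instead of ozone and sets out from 13. Lemieux–Johnson cleavage (OsO4 cat., NaIO4, 2,6-lutidine, dioxane/H2O) should give methyl (4R)-4-ethyl-3,6-dioxooctanoate F1. Hydrogen peroxide in MeCN at 0 °C should add across the 1,4-diketone to give the bis-hemiketal methyl 2-[(4R)-4,6-diethyl-3,6-dihydroxy-1,2-dioxan-3-yl]acetate F2. With 2,6-lutidine and Me3SiOTf both hydroxyls are capped as methyl 2-[(4R)-4,6-diethyl-3,6-bis(trimethylsilyloxy)-1,2-dioxan-3-yl]acetate F3, and allyltrimethylsilane with Me3SiOTf then substitutes at C6 as in step 7. The fallback comes back to the route at 21.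

Step 8. Ionisation at C3 may occur by loss of the ring oxygen instead of the silyloxy group (ring opening and reduction to an open-chain product), the cation may lose a proton to the exocyclic enoate, or hydride delivery may show poor facial selectivity. The fallback brings C3 into the ring already at the C–H level by oxa-Michael closure and sets out from 7. LiBH4 should give (2R)-2-ethyl-4-methylidenehexan-1-ol F4, Dess–Martin oxidation (2R)-2-ethyl-4-methylidenehexanal F5, and Wittig reaction with Ph3P=CHCO2Me methyl (2E,4R)-4-ethyl-6-methylideneoct-2-enoate F6. Ozonolysis in methanol at −78 °C should give methyl (2E,4R)-4-ethyl-6-hydroperoxy-6-methoxyoct-2-enoate F7. Catalytic Et2NH in CF3CH2OH should then close F7 by conjugate addition to methyl 2-[(3S,4R)-4,6-diethyl-6-methoxy-1,2-dioxan-3-yl]acetate F8, the 3,4-trans isomer being favoured because the addition is reversible. Allylation of F8 with 18 and Me3SiOTf as in step 7 comes back to the route at 23.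

Step 9. The palladium hydride may cleave the O–O bond, or may fail to engage the hindered alkene next to the quaternary carbon. The fallback avoids isomerisation by installing an allene that ozone cleaves directly, and sets out from 17. The capping and substitution conditions of step 7, with propargyltrimethylsilane in place of 18 (SE2' attack), should give methyl 2-[(4R,6S)-4,6-diethyl-6-(propa-1,2-dien-1-yl)-3-(trimethylsilyloxy)-1,2-dioxan-3-yl]acetate F9. Et3SiH and Me3SiOTf as in step 8 should give methyl 2-[(3S,4R,6S)-4,6-diethyl-6-(propa-1,2-dien-1-yl)-1,2-dioxan-3-yl]acetate F10. Ozonolysis (O3, CH2Cl2, −78 °C; PPh3) cleaves both allene double bonds and comes back to the route at 26.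

**Further compounds**

F1 | step 6 | methyl (4R)-4-ethyl-3,6-dioxooctanoate | CCC(=O)C[C@@H](CC)C(=O)CC(=O)OC
F2 | step 6 | methyl 2-[(4R)-4,6-diethyl-3,6-dihydroxy-1,2-dioxan-3-yl]acetate | CCC1(O)C[C@@H](CC)C(O)(CC(=O)OC)OO1
F3 | step 6 | methyl 2-[(4R)-4,6-diethyl-3,6-bis(trimethylsilyloxy)-1,2-dioxan-3-yl]acetate | CCC1(O[Si](C)(C)C)C[C@@H](CC)C(O[Si](C)(C)C)(CC(=O)OC)OO1
F4 | step 8 | (2R)-2-ethyl-4-methylidenehexan-1-ol | C=C(CC)C[C@@H](CC)CO
F5 | step 8 | (2R)-2-ethyl-4-methylidenehexanal | C=C(CC)C[C@@H](CC)C=O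
F6 | step 8 | methyl (2E,4R)-4-ethyl-6-methylideneoct-2-enoate | C=C(CC)C[C@@H](CC)/C=C/C(=O)OC
F7 | step 8 | methyl (2E,4R)-4-ethyl-6-hydroperoxy-6-methoxyoct-2-enoate | CCC(OC)(OO)C[C@@H](CC)/C=C/C(=O)OC
F8 | step 8 | methyl 2-[(3S,4R)-4,6-diethyl-6-methoxy-1,2-dioxan-3-yl]acetate | CCC1(OC)C[C@@H](CC)[C@H](CC(=O)OC)OO1
F9 | step 9 | methyl 2-[(4R,6S)-4,6-diethyl-6-(propa-1,2-dien-1-yl)-3-(trimethylsilyloxy)-1,2-dioxan-3-yl]acetate | C=C=C[C@]1(CC)C[C@@H](CC)C(O[Si](C)(C)C)(CC(=O)OC)OO1
F10 | step 9 | methyl 2-[(3S,4R,6S)-4,6-diethyl-6-(propa-1,2-dien-1-yl)-1,2-dioxan-3-yl]acetate | C=C=C[C@]1(CC)C[C@@H](CC)[C@H](CC(=O)OC)OO1
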